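**Plan** (flavan numbering: O1, C2, C3, C4, C4a–C8a; ring A = benzo ring, ring B = aryl on C2, ring C = pyran)
1. Retrosynthesis: cut the ester at O3–C(=O) and take the side-chain carbinol back to a β-keto ester; cut C3–O3 and C2–H together (hydroboration retron, giving an achiral 4H-chromene); cut C3–C4 of ring C; take the O1–C2 enol ether back to an aryl ester of the ring A phenol and the ring B acid.
2. Enabling feature: C4 is a benzylic carbon whose ipso carbon C4a has O1, O5 and O7 ortho, ortho and para, so a C4 cation forms at −78 °C; C2 carries O1 and ring B, so C2=C3 can be an aryl enol ether with a nucleophilic terminal C3 and an oxocarbenium-stabilised C2.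
3. Forward: rings A and B are joined through O1 (ester, then methylenation, which brings in C3); ring C closes by C4–C3 bond formation with C2 kept sp2 (helpers: OMe leaving group on C4, C2=C3 unsaturation), so no stereocentre has to survive ring closure.
4. Stereochemistry: one syn hydroboration of C2=C3 with IpcBH2 from (+)-α-pinene sets C2 (R) and C3 (S), trans by mechanism; the side-chain carbinol (S) comes from hydrogenation of the β-keto ester with [RuCl(C6H6)((S)-BINAP)]Cl after it is attached at O3.
5. End game: one hydrogenolysis removes all six benzyl ethers.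

Key step: step 5

Remark: the SMILES is taken as binding; it describes (2R,3S) in ring C (2,3-trans) and (3S) in the side chain, and the route is planned for this isomer.

**Step 1**
Reactants: 1 2,4,6-trihydroxybenzaldehyde
Product: 2 2,4-bis(benzyloxy)-6-hydroxybenzaldehyde
Conditions: BnBr (2.1 equiv), K2CO3, DMF, 0 to 23 °C
Reagents that add atoms: benzyl bromide, BrCc1ccccc1
Why: Williamson etherification; the hydroxyl that is hydrogen-bonded to the formyl group is the least nucleophilic, so two equivalents of benzyl bromide should alkylate the other two phenols and leave that one free.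

**Step 2**
Reactants: 2 2,4-bis(benzyloxy)-6-hydroxybenzaldehyde
Product: 4 3,5-bis(benzyloxy)-2-(methoxymethyl)phenol, via hydroxymethyl phenol 3 (not isolated)
Conditions: NaBH4, THF/MeOH, 0 °C; then Amberlyst 15 (H+ form), MeOH, 23 °C
Reagents that add atoms: methanol, CO
Why: Borohydride reduction of the aldehyde followed by acid-catalysed SN1-type etherification in methanol; the benzylic carbon is activated by three ortho/para oxygen donors, so it should exchange OH for OMe under mild acid while the phenol stays free.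

**Step 3**
Reactants: 4 3,5-bis(benzyloxy)-2-(methoxymethyl)phenol; 5 3,4-bis(benzyloxy)benzoic acid
Product: 6 3,5-bis(benzyloxy)-2-(methoxymethyl)phenyl 3,4-bis(benzyloxy)benzoate
Conditions: DCC, DMAP (cat.), CH2Cl2, 0 to 23 °C
Reagents that add atoms: none
Why: Steglich esterification joins ring B to the phenol oxygen that becomes O1 under neutral conditions that leave the acid-labile benzylic methyl ether intact.

**Step 4**
Reactants: 6 3,5-bis(benzyloxy)-2-(methoxymethyl)phenyl 3,4-bis(benzyloxy)benzoate
Product: 7 1,5-bis(benzyloxy)-3-({1-[3,4-bis(benzyloxy)phenyl]ethenyl}oxy)-2-(methoxymethyl)benzene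
Conditions: (C5H5)2Ti(CH3)2 (dimethyltitanocene, 3 equiv), toluene/THF, 65 °C, dark; filtration through basic alumina
Reagents that add atoms: dimethyltitanocene, C[Ti](C)(C1C=CC=C1)C1C=CC=C1
Why: Petasis methylenation of an aryl ester; the titanium methylidene formed on heating should convert C=O into C=CH2 without acid or base, which creates the O1–C2 enol ether and brings in C3.

**Step 5**
Reactants: 7 1,5-bis(benzyloxy)-3-({1-[3,4-bis(benzyloxy)phenyl]ethenyl}oxy)-2-(methoxymethyl)benzene
Product: 10 5,7-bis(benzyloxy)-2-[3,4-bis(benzyloxy)phenyl]-4H-chromene, via benzylic cation triflate 8 (not isolated), via chromanylium triflate 9 (not isolated)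
Conditions: TMSOTf (1.1 equiv), 2,6-di-tert-butyl-4-methylpyridine (1.5 equiv), CH2Cl2 (0.005 M), −78 to −40 °C; Et3N, then aq NaHCO3
Reagents that add atoms: none
Why: Proposed new method: TMSOTf silylates the methoxy oxygen and the C4–O bond ionises to benzylic cation 8, stabilised by O1, O5 and O7 through ring A; the terminal enol ether carbon C3 attacks C4 to give oxocarbenium ion 9 (C2 cation stabilised by O1 and ring B), and the hindered pyridine removes a proton from C3 to leave the C2=C3 enol ether of 10. The closest known reaction types are the Lewis-acid alkylation of enol ethers by stabilised benzylic cations (Prins-type cation–olefin cyclisation) and the addition of enol ethers to ortho-quinone methides; what is new is the intramolecular case through an aryl vinyl ether. Ring C closes in the 6-endo-trig mode with respect to C2=C3, the only mode that places the positive charge on the oxygen- and aryl-substituted C2; the 5-exo mode through C2 would leave a primary cation on C3. No stereocentre is formed, because 10 is achiral, which is the reason for closing the ring at this oxidation level. The step needs chemoselective ionisation (only the C4–OMe bond is activated by three donor oxygens; the aryl benzyl ethers are not), ring closure ahead of intermolecular Friedel–Crafts alkylation (secured by 0.005 M dilution and the six-membered transition state), and survival of the acid-labile enol ethers 7 and 10 (secured by the pyridine base and the amine quench at −78 °C).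

**Step 6**
Reactants: 10 5,7-bis(benzyloxy)-2-[3,4-bis(benzyloxy)phenyl]-4H-chromene
Product: 12 (2R,3S)-5,7-bis(benzyloxy)-2-[3,4-bis(benzyloxy)phenyl]chroman-3-ol, via chromanyl(isopinocampheyl)borane 11 (not isolated)
Conditions: IpcBH2 (monoisopinocampheylborane from (+)-α-pinene, 2 equiv), THF, −25 °C; then 3 M NaOH, 30% H2O2, 0 to 23 °C
Reagents that add atoms: hydrogen peroxide, OO
Why: Brown asymmetric hydroboration of a trisubstituted enol ether and oxidation with retention; boron adds to the enol ether β-carbon C3 and hydrogen to C2 from the same face, so the C2 aryl group and the C3 oxygen are trans by mechanism, and the isopinocampheyl group should select the face that gives (2R,3S), by analogy with 1-arylcycloalkenes, which this reagent converts into (1S,2R)-trans-2-arylcycloalkanols.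

**Step 7**
Reactants: 13 methyl acetoacetate; 14 1,2-bis(benzyloxy)-4-(chloromethyl)benzene
Product: 16 methyl 5-[3,4-bis(benzyloxy)phenyl]-3-oxopentanoate, via acetoacetate dianion 15 (not isolated)
Conditions: NaH, THF, 0 °C; n-BuLi, 0 °C; then 14, 0 to 23 °C; aq HCl
Reagents that add atoms: none
Why: Acetoacetate dianion γ-alkylation; the more basic terminal carbanion of the dianion should displace the benzylic chloride (SN2) and give the five-carbon chain in one step.

**Step 8**
Reactants: 12 (2R,3S)-5,7-bis(benzyloxy)-2-[3,4-bis(benzyloxy)phenyl]chroman-3-ol; 16 methyl 5-[3,4-bis(benzyloxy)phenyl]-3-oxopentanoate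
Product: 17 (2R,3S)-5,7-bis(benzyloxy)-2-[3,4-bis(benzyloxy)phenyl]chroman-3-yl 5-[3,4-bis(benzyloxy)phenyl]-3-oxopentanoate
Conditions: DMAP (0.3 equiv), toluene, reflux, condensate returned through 4 Å molecular sieves (removal of MeOH)
Reagents that add atoms: none
Why: DMAP-catalysed thermal transesterification, which is specific to β-keto esters and is driven by removal of methanol, should acylate the equatorial secondary 3-OH without an activating reagent and without touching C2 or C3.

**Step 9**
Reactants: 17 (2R,3S)-5,7-bis(benzyloxy)-2-[3,4-bis(benzyloxy)phenyl]chroman-3-yl 5-[3,4-bis(benzyloxy)phenyl]-3-oxopentanoate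
Product: 18 (2R,3S)-5,7-bis(benzyloxy)-2-[3,4-bis(benzyloxy)phenyl]chroman-3-yl (3S)-5-[3,4-bis(benzyloxy)phenyl]-3-hydroxypentanoate
Conditions: H2 (10 atm), [RuCl(C6H6)((S)-BINAP)]Cl (1 mol %), EtOH/CH2Cl2, 50 °C
Reagents that add atoms: none
Why: Noyori asymmetric hydrogenation of a β-keto ester; the ester carbonyl chelates ruthenium and the (S)-BINAP ligand should deliver hydrogen to the ketone face that gives the (3S) carbinol under catalyst control (the (R) ligand gives (R)-3-hydroxybutanoate from acetoacetate), while aryl benzyl ethers are inert to this catalyst.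

**Step 10**
Reactants: 18 (2R,3S)-5,7-bis(benzyloxy)-2-[3,4-bis(benzyloxy)phenyl]chroman-3-yl (3S)-5-[3,4-bis(benzyloxy)phenyl]-3-hydroxypentanoate
Product: 19 phylloflavan [(2R,3S)-2-(3,4-dihydroxyphenyl)-5,7-dihydroxychroman-3-yl (3S)-5-(3,4-dihydroxyphenyl)-3-hydroxypentanoate]
Conditions: H2 (1 atm), Pd(OH)2 on carbon, THF/MeOH, 23 °C
Reagents that add atoms: none
Why: Catalytic hydrogenolysis should cleave the six aryl benzyl ethers in one operation; the ester is inert and the C2–O1 benzylic bond, being part of ring C, is expected to survive these mild neutral conditions.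

**Compound list**
1 | 2,4,6-trihydroxybenzaldehyde | O=Cc1c(O)cc(O)cc1O | starting material
2 | 2,4-bis(benzyloxy)-6-hydroxybenzaldehyde | O=Cc1c(O)cc(OCc2ccccc2)cc1OCc1ccccc1 | intermediate
3 | 3,5-bis(benzyloxy)-2-(hydroxymethyl)phenol | OCc1c(O)cc(OCc2ccccc2)cc1OCc1ccccc1 | intermediate (not isolated)
4 | 3,5-bis(benzyloxy)-2-(methoxymethyl)phenol | COCc1c(O)cc(OCc2ccccc2)cc1OCc1ccccc1 | intermediate
5 | 3,4-bis(benzyloxy)benzoic acid | OC(=O)c1ccc(OCc2ccccc2)c(OCc2ccccc2)c1 | starting material
6 | 3,5-bis(benzyloxy)-2-(methoxymethyl)phenyl 3,4-bis(benzyloxy)benzoate | COCc1c(OC(=O)c2ccc(OCc3ccccc3)c(OCc3ccccc3)c2)cc(OCc2ccccc2)cc1OCc1ccccc1 | intermediate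
7 | 1,5-bis(benzyloxy)-3-({1-[3,4-bis(benzyloxy)phenyl]ethenyl}oxy)-2-(methoxymethyl)benzene | COCc1c(OC(=C)c2ccc(OCc3ccccc3)c(OCc3ccccc3)c2)cc(OCc2ccccc2)cc1OCc1ccccc1 | intermediate
8 | [2,4-bis(benzyloxy)-6-({1-[3,4-bis(benzyloxy)phenyl]ethenyl}oxy)phenyl]methylium trifluoromethanesulfonate | [CH2+]c1c(OC(=C)c2ccc(OCc3ccccc3)c(OCc3ccccc3)c2)cc(OCc2ccccc2)cc1OCc1ccccc1.[O-]S(=O)(=O)C(F)(F)F | intermediate (not isolated)
9 | 5,7-bis(benzyloxy)-2-[3,4-bis(benzyloxy)phenyl]-3,4-dihydrochromenylium trifluoromethanesulfonate (C2 oxocarbenium ion) | C1Cc2c(OCc3ccccc3)cc(OCc3ccccc3)cc2[O+]=C1c1ccc(OCc2ccccc2)c(OCc2ccccc2)c1.[O-]S(=O)(=O)C(F)(F)F | intermediate (not isolated)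
10 | 5,7-bis(benzyloxy)-2-[3,4-bis(benzyloxy)phenyl]-4H-chromene | C1(c2ccc(OCc3ccccc3)c(OCc3ccccc3)c2)=CCc2c(OCc3ccccc3)cc(OCc3ccccc3)cc2O1 | intermediate
11 | [(2S,3S)-5,7-bis(benzyloxy)-2-[3,4-bis(benzyloxy)phenyl]chroman-3-yl](isopinocampheyl)borane | C[C@H]1[C@H](B[C@H]3Cc4c(OCc5ccccc5)cc(OCc5ccccc5)cc4O[C@@H]3c3ccc(OCc4ccccc4)c(OCc4ccccc4)c3)C[C@@H]2C[C@H]1C2(C)C | intermediate (not isolated)
12 | (2R,3S)-5,7-bis(benzyloxy)-2-[3,4-bis(benzyloxy)phenyl]chroman-3-ol | O[C@H]1Cc2c(OCc3ccccc3)cc(OCc3ccccc3)cc2O[C@@H]1c1ccc(OCc2ccccc2)c(OCc2ccccc2)c1 | intermediate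
13 | methyl acetoacetate | COC(=O)CC(C)=O | starting material
14 | 1,2-bis(benzyloxy)-4-(chloromethyl)benzene | ClCc1ccc(OCc2ccccc2)c(OCc2ccccc2)c1 | starting material
15 | sodium lithium dianion (bis-enolate) of methyl acetoacetate | [Na+].[Li+].C=C([O-])C=C([O-])OC | intermediate (not isolated)
16 | methyl 5-[3,4-bis(benzyloxy)phenyl]-3-oxopentanoate | COC(=O)CC(=O)CCc1ccc(OCc2ccccc2)c(OCc2ccccc2)c1 | intermediate
17 | (2R,3S)-5,7-bis(benzyloxy)-2-[3,4-bis(benzyloxy)phenyl]chroman-3-yl 5-[3,4-bis(benzyloxy)phenyl]-3-oxopentanoate | O=C(CC(=O)CCc1ccc(OCc2ccccc2)c(OCc2ccccc2)c1)O[C@H]1Cc2c(OCc3ccccc3)cc(OCc3ccccc3)cc2O[C@@H]1c1ccc(OCc2ccccc2)c(OCc2ccccc2)c1 | intermediate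
18 | (2R,3S)-5,7-bis(benzyloxy)-2-[3,4-bis(benzyloxy)phenyl]chroman-3-yl (3S)-5-[3,4-bis(benzyloxy)phenyl]-3-hydroxypentanoate | O=C(C[C@@H](O)CCc1ccc(OCc2ccccc2)c(OCc2ccccc2)c1)O[C@H]1Cc2c(OCc3ccccc3)cc(OCc3ccccc3)cc2O[C@@H]1c1ccc(OCc2ccccc2)c(OCc2ccccc2)c1 | intermediate
19 | phylloflavan [(2R,3S)-2-(3,4-dihydroxyphenyl)-5,7-dihydroxychroman-3-yl (3S)-5-(3,4-dihydroxyphenyl)-3-hydroxypentanoate] | O=C(C[C@@H](O)CCc1ccc(O)c(O)c1)O[C@H]1Cc2c(O)cc(O)cc2O[C@@H]1c1ccc(O)c(O)c1 | target

**Step count and risks**
Total steps: 10. Longest linear sequence: 9 steps (steps 1 to 6, 8, 9, 10, from 1).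

Steps most likely to fail:

1. Step 5 (Proposed new method). The benzylic cation may alkylate the electron-rich rings or the enol ether of a second molecule faster than it closes ring C, or adventitious acid may protonate and hydrolyse the enol ethers. Fallback with known chemistry, which closes ring C at O1–C2 instead: it sets out from 2. Claisen–Schmidt condensation of 2 with commercial 1-[3,4-bis(benzyloxy)phenyl]ethanone (KOH, EtOH) should give (E)-3-[2,4-bis(benzyloxy)-6-hydroxyphenyl]-1-[3,4-bis(benzyloxy)phenyl]prop-2-en-1-one F1. Hydrogenation of the C=C bond only (H2, RhCl(PPh3)3, benzene/EtOH) should give 3-[2,4-bis(benzyloxy)-6-hydroxyphenyl]-1-[3,4-bis(benzyloxy)phenyl]propan-1-one F2. Acid-catalysed cyclodehydration of the ketophenol (pyridinium p-toluenesulfonate, toluene, reflux, water removal) should give 10, where the route is rejoined.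

2. Step 6. The chiral borane may discriminate poorly between the faces of this enol ether, or the β-aryloxyalkylborane may open ring C by β-elimination; should the sense of induction be opposite to the analogy, the reagent from (−)-α-pinene would be used. Fallback by resolution: it sets out from 10. Hydroboration with BH3·THF and oxidation (H2O2, NaOH), the known racemic version for this class, should give 12 together with its enantiomer, (2S,3R)-5,7-bis(benzyloxy)-2-[3,4-bis(benzyloxy)phenyl]chroman-3-ol F3. The mixture is taken through steps 8 and 9. Step 8 should give, beside 17, the (2S,3R)-chromanyl keto ester F4. Because step 9 is catalyst-controlled, it should give 18 and its diastereomer, the (2S,3R)-chromanyl (3S)-hydroxy ester F5. The diastereomers are separated by chromatography or crystallisation, and the route is rejoined at 18.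

3. Step 2. Phenoxide-assisted loss of hydroxide from 3 may give an ortho-quinone methide that is reduced further to the methylphenol, or the electron-rich hydroxybenzyl cation may condense with itself before methanol captures it. Fallback that avoids the free hydroxymethyl phenol: it sets out from 2. The phenol is esterified first with 5 (DCC, DMAP, CH2Cl2) to 3,5-bis(benzyloxy)-2-formylphenyl 3,4-bis(benzyloxy)benzoate F6, which cannot form the quinone methide. Reductive etherification of the formyl group (Et3SiH, MeOSiMe3, catalytic TMSOTf, CH2Cl2, −78 °C) should give 6, where the route is rejoined.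

**Further compounds**
F1 | step 5 | (E)-3-[2,4-bis(benzyloxy)-6-hydroxyphenyl]-1-[3,4-bis(benzyloxy)phenyl]prop-2-en-1-one | O=C(/C=C/c1c(O)cc(OCc2ccccc2)cc1OCc1ccccc1)c1ccc(OCc2ccccc2)c(OCc2ccccc2)c1
F2 | step 5 | 3-[2,4-bis(benzyloxy)-6-hydroxyphenyl]-1-[3,4-bis(benzyloxy)phenyl]propan-1-one | O=C(CCc1c(O)cc(OCc2ccccc2)cc1OCc1ccccc1)c1ccc(OCc2ccccc2)c(OCc2ccccc2)c1
F3 | step 6 | (2S,3R)-5,7-bis(benzyloxy)-2-[3,4-bis(benzyloxy)phenyl]chroman-3-ol | O[C@@H]1Cc2c(OCc3ccccc3)cc(OCc3ccccc3)cc2O[C@H]1c1ccc(OCc2ccccc2)c(OCc2ccccc2)c1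
F4 | step 6 | (2S,3R)-5,7-bis(benzyloxy)-2-[3,4-bis(benzyloxy)phenyl]chroman-3-yl 5-[3,4-bis(benzyloxy)phenyl]-3-oxopentanoate | O=C(CC(=O)CCc1ccc(OCc2ccccc2)c(OCc2ccccc2)c1)O[C@@H]1Cc2c(OCc3ccccc3)cc(OCc3ccccc3)cc2O[C@H]1c1ccc(OCc2ccccc2)c(OCc2ccccc2)c1
F5 | step 6 | (2S,3R)-5,7-bis(benzyloxy)-2-[3,4-bis(benzyloxy)phenyl]chroman-3-yl (3S)-5-[3,4-bis(benzyloxy)phenyl]-3-hydroxypentanoate | O=C(C[C@@H](O)CCc1ccc(OCc2ccccc2)c(OCc2ccccc2)c1)O[C@@H]1Cc2c(OCc3ccccc3)cc(OCc3ccccc3)cc2O[C@H]1c1ccc(OCc2ccccc2)c(OCc2ccccc2)c1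
F6 | step 2 | 3,5-bis(benzyloxy)-2-formylphenyl 3,4-bis(benzyloxy)benzoate | O=Cc1c(OC(=O)c2ccc(OCc3ccccc3)c(OCc3ccccc3)c2)cc(OCc2ccccc2)cc1OCc1ccccc1
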